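**Retrosynthetic overview**

1. Disconnection of the C9–C11 bond. C10 is sp2 in the target (the C10=C1 olefin at the fusion of rings A and B), so it can be a ring B ketone at the key step. The quaternary C9 (CH3, CH2Ar) and its neighbour C8 (H, CH3), with the two methyl groups cis, are then the α and β carbons of 2-methylcyclohex-2-en-1-one.
2. Key step: copper-catalysed asymmetric conjugate addition of methyl to C8 and, in the same flask, benzylation of the C9 enolate anti to the new methyl by the arylmethyl bromide (C8 set by the catalyst, C9 relayed from C8).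
3. Ring A is then built on C10/C5: enol triflate, iron-catalysed coupling with a homoprenyl Grignard reagent, Shi epoxidation (C3), and a titanocene-mediated radical epoxy-olefin cyclisation that forms C4–C5, sets H5 and leaves the C10=C1 olefin.
4. Arene: a C2-symmetric 2,6-disilyloxy-4-(silyloxymethyl)benzyl bromide from 3,5-dihydroxy-4-methylbenzoic acid. The aldehyde comes last by ortho-formylation, because the two free ring positions are equivalent.
5. Ring order: arene bought; ring B bought as the enone and substituted in step 6; ring A closed in step 10.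

Key step: step 6

Assumption: the ortho-(hydroxymethyl)benzaldehyde is taken in its open form, which the hydrogen bond from the neighbouring phenol should favour over the cyclic lactol.
Abbreviations: TBS = tert-butyldimethylsilyl; Ar = 2,6-bis(TBSO)-4-(TBSOCH2)phenyl.

**Route**

Step 1
Reactants: 1 3,5-dihydroxy-4-methylbenzoic acid
Product: 2 methyl 3,5-dihydroxy-4-methylbenzoate
Conditions: MeOH, H2SO4 (cat.), reflux
Reagents that add atoms: methanol, CO
Why: Fischer esterification of an unhindered benzoic acid should proceed cleanly and leave the phenols untouched.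

Step 2
Reactants: 2 methyl 3,5-dihydroxy-4-methylbenzoate
Product: 3 methyl 3,5-bis(TBSO)-4-methylbenzoate
Conditions: TBSCl, imidazole, DMF, rt
Reagents that add atoms: tert-butyldimethylsilyl chloride (TBSCl), CC(C)(C)[Si](C)(C)Cl
Why: Imidazole-promoted silylation of both phenols masks the acidic OH groups for the radical bromination and the organometallic steps, in a form that can later be removed without acid.

Step 3
Reactants: 3 methyl 3,5-bis(TBSO)-4-methylbenzoate
Product: 4 methyl 4-(bromomethyl)-3,5-bis(TBSO)benzoate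
Conditions: NBS, AIBN (cat.), PhCF3, 85 °C
Reagents that add atoms: N-bromosuccinimide (NBS), O=C1CCC(=O)N1Br
Why: Wohl–Ziegler bromination should attack the only benzylic CH3, because the ester deactivates the ring toward electrophilic bromination.

Step 4
Reactants: 4 methyl 4-(bromomethyl)-3,5-bis(TBSO)benzoate
Product: 5 [4-(bromomethyl)-3,5-bis(TBSO)phenyl]methanol
Conditions: i-Bu2AlH, CH2Cl2, −78 °C; aq. KNaC4H4O6
Reagents that add atoms: none
Why: Ester reduction by i-Bu2AlH at low temperature should give the primary alcohol without touching the benzylic C–Br bond or the aryl silyl ethers.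

Step 5
Reactants: 5 [4-(bromomethyl)-3,5-bis(TBSO)phenyl]methanol
Product: 6 {[4-(bromomethyl)-3,5-bis(TBSO)phenyl]methoxy}(tert-butyl)dimethylsilane (ArCH2Br)
Conditions: TBSOTf, 2,6-lutidine, CH2Cl2, −78 °C
Reagents that add atoms: tert-butyldimethylsilyl triflate (TBSOTf), CC(C)(C)[Si](C)(C)OS(=O)(=O)C(F)(F)F
Why: Silyl triflate silylation with a hindered pyridine base protects the alcohol, and 2,6-lutidine is too hindered to be quaternised by the reactive benzylic bromide.

Step 6
Reactants: 7 2-methylcyclohex-2-en-1-one; 6 ArCH2Br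
Product: 10 (2S,3R)-2-(ArCH2)-2,3-dimethylcyclohexan-1-one, via dimethylaluminium enolate 8 (not isolated), via lithium aluminate enolate 9 (not isolated)
Conditions: 7, AlMe3, copper thiophene-2-carboxylate (CuTC, monovalent copper, 2 mol %), binaphthyl-2,2'-diyl N,N-bis(1-phenylethyl)phosphoramidite (4 mol %, enantiomer that gives 3R), Et2O, −30 °C; then MeLi, THF/DMPU, −30 °C; then 6, −30 to 0 °C
Reagents that add atoms: trimethylaluminium (AlMe3), C[Al](C)C
Why: A copper–phosphoramidite complex transfers one methyl group of AlMe3 to C8 of enone 7 in a 1,4-addition, which gives the dimethylaluminium enolate 8 with its double bond fixed between C9 and C10; MeLi turns it into the nucleophilic aluminate 9, which is alkylated at C9 by the benzylic bromide 6. The closest known reaction type is the copper-catalysed asymmetric conjugate addition of trialkylaluminium or Grignard reagents to 2-methylcyclohexenone with trapping of the enolate by allyl and benzyl halides. No ring is closed; the step is a three-component coupling that forms the C8–CH3 and C9–C11 bonds and joins ring B to the arene. C8 is set by the ligand (face selection in the methyl transfer) and C9 by the substrate: A(1,2) strain with the C9 methyl turns the C8 methyl pseudoaxial and the electrophile enters anti to it, so the arylmethyl group ends trans to the C8 methyl and the two methyl groups cis. The step needs 1,4- instead of 1,2-addition, C- instead of O-alkylation and no enolate equilibration toward C5; copper catalysis should secure the first, and the regiospecific generation of the enolate together with the high reactivity of a benzylic bromide flanked by two oxygen atoms should secure the others.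

Step 7
Reactants: 10 (2S,3R)-2-(ArCH2)-2,3-dimethylcyclohexan-1-one
Product: 12 (5R,6S)-6-(ArCH2)-5,6-dimethylcyclohex-1-en-1-yl trifluoromethanesulfonate, via potassium enolate 11 (not isolated)
Conditions: KN(SiMe3)2, THF, −78 °C; then PhNTf2, −78 °C to rt
Reagents that add atoms: N-phenylbis(trifluoromethanesulfonimide) (PhNTf2), FC(F)(F)S(=O)(=O)N(c1ccccc1)S(=O)(=O)C(F)(F)F
Why: Enolisation can occur only toward C5 because C9 is quaternary, so O-triflation of the potassium enolate (enol triflate formation) should give the C5=C10 triflate as a single regioisomer.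

Step 8
Reactants: 12 (5R,6S)-6-(ArCH2)-5,6-dimethylcyclohex-1-en-1-yl trifluoromethanesulfonate; 13 5-bromo-2-methylpent-2-ene
Product: 15 (5R,6S)-6-(ArCH2)-5,6-dimethyl-1-(4-methylpent-3-en-1-yl)cyclohex-1-ene, via (4-methylpent-3-en-1-yl)magnesium bromide 14 (not isolated)
Conditions: 13, Mg, THF, rt; then 12, Fe(acac)3 (5 mol %), THF/NMP, −30 to 0 °C
Reagents that add atoms: none
Why: Iron-catalysed Kumada-type cross-coupling of an alkenyl triflate with a primary alkyl Grignard reagent is fast at low temperature, tolerates silyl ethers and attaches C1–C4 to C10 with the olefin held at C5=C10.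

Step 9
Reactants: 15 (5R,6S)-6-(ArCH2)-5,6-dimethyl-1-(4-methylpent-3-en-1-yl)cyclohex-1-ene
Product: 16 (3S)-3-{2-[(5R,6S)-6-(ArCH2)-5,6-dimethylcyclohex-1-en-1-yl]ethyl}-2,2-dimethyloxirane
Conditions: 1,2:4,5-di-O-isopropylidene-β-L-erythro-2,3-hexodiulo-2,6-pyranose (L-fructose-derived ketone catalyst, 30 mol %), KHSO5, K2CO3, Bu4NHSO4, MeCN/CH2(OMe)2/aq. Na2B4O7 buffer (pH 10.5), 0 °C
Reagents that add atoms: potassium peroxymonosulfate (KHSO5), [K+].[O-]S(=O)(=O)OO
Why: In the Shi epoxidation the chiral dioxirane should oxidise the open Me2C=CH terminus in preference to the ring olefin shielded by the quaternary C9, and the catalyst enantiomer (spiro transition state) is expected to set C3 as S.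

Step 10
Reactants: 16 (3S)-3-{2-[(5R,6S)-6-(ArCH2)-5,6-dimethylcyclohex-1-en-1-yl]ethyl}-2,2-dimethyloxirane
Product: 17 (2S,5S,6R,8aR)-5-(ArCH2)-1,1,5,6-tetramethyl-1,2,3,5,6,7,8,8a-octahydronaphthalen-2-ol
Conditions: Cp2TiCl2 (2.5 equiv), Mn dust, THF, rt (gives Cp2TiCl, trivalent titanium); slow addition of 16; then dilute aq. HCl
Reagents that add atoms: none
Why: In a titanocene-mediated radical epoxy-polyene cyclisation, Cp2TiCl opens the epoxide homolytically to the tertiary C4 radical, which closes ring A by 6-endo addition to C5 through a chair transition state with the titanoxy group equatorial and on the face anti to the pseudoaxial C9 methyl (so H5 ends trans to the C3 oxygen and cis to the C9 methyl), and a second Cp2TiCl then removes hydrogen from C1, the only unhindered neighbour of the C10 radical, to leave the C10=C1 olefin.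

Step 11
Reactants: 17 (2S,5S,6R,8aR)-5-(ArCH2)-1,1,5,6-tetramethyl-1,2,3,5,6,7,8,8a-octahydronaphthalen-2-ol
Product: 18 5-[(tert-butyldimethylsilyloxy)methyl]-2-{[(1S,2R,4aR,6S)-6-hydroxy-1,2,5,5-tetramethyl-1,2,3,4,4a,5,6,7-octahydronaphthalen-1-yl]methyl}benzene-1,3-diol
Conditions: K2CO3, MeOH/THF, 0 °C to rt
Reagents that add atoms: none
Why: Base-catalysed methanolysis cleaves aryl silyl ethers (phenoxide leaving group) far faster than the primary alkyl silyl ether, and the basic medium cannot protonate the C10=C1 olefin.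

Step 12
Reactants: 18 bis-phenol (benzylic TBS ether)
Product: 19 6-[(tert-butyldimethylsilyloxy)methyl]-2,4-dihydroxy-3-{[(1S,2R,4aR,6S)-6-hydroxy-1,2,5,5-tetramethyl-1,2,3,4,4a,5,6,7-octahydronaphthalen-1-yl]methyl}benzaldehyde
Conditions: MgCl2, Et3N, (CH2O)n, THF, reflux
Reagents that add atoms: paraformaldehyde (as formaldehyde), C=O
Why: Magnesium phenoxide-directed ortho-formylation (Casnati–Skattebøl) should give one aldehyde, because the two free ring positions are equivalent by symmetry and the first formyl group deactivates the ring toward a second one.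

Step 13
Reactants: 19 aldehyde (benzylic TBS ether)
Product: 20 2,4-dihydroxy-6-(hydroxymethyl)-3-{[(1S,2R,4aR,6S)-6-hydroxy-1,2,5,5-tetramethyl-1,2,3,4,4a,5,6,7-octahydronaphthalen-1-yl]methyl}benzaldehyde (target)
Conditions: Bu4NF, THF, 0 °C; aq. NH4Cl
Reagents that add atoms: none
Why: Fluoride-mediated desilylation removes the primary benzylic TBS ether under near-neutral conditions, which avoids acid-induced addition of the free phenol to the C10=C1 olefin.

**Compound list**

1 | 3,5-dihydroxy-4-methylbenzoic acid | Cc1c(O)cc(C(=O)O)cc1O | starting material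
2 | methyl 3,5-dihydroxy-4-methylbenzoate | Cc1c(O)cc(C(=O)OC)cc1O | intermediate
3 | methyl 3,5-bis(tert-butyldimethylsilyloxy)-4-methylbenzoate | Cc1c(O[Si](C)(C)C(C)(C)C)cc(C(=O)OC)cc1O[Si](C)(C)C(C)(C)C | intermediate
4 | methyl 4-(bromomethyl)-3,5-bis(tert-butyldimethylsilyloxy)benzoate | BrCc1c(O[Si](C)(C)C(C)(C)C)cc(C(=O)OC)cc1O[Si](C)(C)C(C)(C)C | intermediate
5 | [4-(bromomethyl)-3,5-bis(tert-butyldimethylsilyloxy)phenyl]methanol | BrCc1c(O[Si](C)(C)C(C)(C)C)cc(CO)cc1O[Si](C)(C)C(C)(C)C | intermediate
6 | {[4-(bromomethyl)-3,5-bis(tert-butyldimethylsilyloxy)phenyl]methoxy}(tert-butyl)dimethylsilane | BrCc1c(O[Si](C)(C)C(C)(C)C)cc(CO[Si](C)(C)C(C)(C)C)cc1O[Si](C)(C)C(C)(C)C | intermediate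
7 | 2-methylcyclohex-2-en-1-one | CC1=CCCCC1=O | starting material
8 | {[(3R)-2,3-dimethylcyclohex-1-en-1-yl]oxy}dimethylaluminium | C[C@@H]1CCCC(O[Al](C)C)=C1C | intermediate
9 | lithium {[(3R)-2,3-dimethylcyclohex-1-en-1-yl]oxy}trimethylaluminate | [Li+].C[C@@H]1CCCC(O[Al-](C)(C)C)=C1C | intermediate
10 | (2S,3R)-2-{[2,6-bis(tert-butyldimethylsilyloxy)-4-(tert-butyldimethylsilyloxymethyl)phenyl]methyl}-2,3-dimethylcyclohexan-1-one | C[C@@H]1CCCC(=O)[C@@]1(C)Cc1c(O[Si](C)(C)C(C)(C)C)cc(CO[Si](C)(C)C(C)(C)C)cc1O[Si](C)(C)C(C)(C)C | intermediate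
11 | potassium (5R,6S)-6-(ArCH2)-5,6-dimethylcyclohex-1-en-1-olate | [K+].C[C@@H]1CCC=C([O-])[C@@]1(C)Cc1c(O[Si](C)(C)C(C)(C)C)cc(CO[Si](C)(C)C(C)(C)C)cc1O[Si](C)(C)C(C)(C)C | intermediate
12 | (5R,6S)-6-(ArCH2)-5,6-dimethylcyclohex-1-en-1-yl trifluoromethanesulfonate | C[C@@H]1CCC=C(OS(=O)(=O)C(F)(F)F)[C@@]1(C)Cc1c(O[Si](C)(C)C(C)(C)C)cc(CO[Si](C)(C)C(C)(C)C)cc1O[Si](C)(C)C(C)(C)C | intermediate
13 | 5-bromo-2-methylpent-2-ene | CC(C)=CCCBr | starting material
14 | (4-methylpent-3-en-1-yl)magnesium bromide | CC(C)=CCC[Mg]Br | intermediate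
15 | (5R,6S)-6-(ArCH2)-5,6-dimethyl-1-(4-methylpent-3-en-1-yl)cyclohex-1-ene | C[C@@H]1CCC=C(CCC=C(C)C)[C@@]1(C)Cc1c(O[Si](C)(C)C(C)(C)C)cc(CO[Si](C)(C)C(C)(C)C)cc1O[Si](C)(C)C(C)(C)C | intermediate
16 | (3S)-3-{2-[(5R,6S)-6-(ArCH2)-5,6-dimethylcyclohex-1-en-1-yl]ethyl}-2,2-dimethyloxirane | C[C@@H]1CCC=C(CC[C@@H]2OC2(C)C)[C@@]1(C)Cc1c(O[Si](C)(C)C(C)(C)C)cc(CO[Si](C)(C)C(C)(C)C)cc1O[Si](C)(C)C(C)(C)C | intermediate
17 | (2S,5S,6R,8aR)-5-(ArCH2)-1,1,5,6-tetramethyl-1,2,3,5,6,7,8,8a-octahydronaphthalen-2-ol | C[C@@H]1CC[C@@H]2C(=CC[C@H](O)C2(C)C)[C@@]1(C)Cc1c(O[Si](C)(C)C(C)(C)C)cc(CO[Si](C)(C)C(C)(C)C)cc1O[Si](C)(C)C(C)(C)C | intermediate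
18 | 5-[(tert-butyldimethylsilyloxy)methyl]-2-{[(1S,2R,4aR,6S)-6-hydroxy-1,2,5,5-tetramethyl-1,2,3,4,4a,5,6,7-octahydronaphthalen-1-yl]methyl}benzene-1,3-diol | C[C@@H]1CC[C@@H]2C(=CC[C@H](O)C2(C)C)[C@@]1(C)Cc1c(O)cc(CO[Si](C)(C)C(C)(C)C)cc1O | intermediate
19 | 6-[(tert-butyldimethylsilyloxy)methyl]-2,4-dihydroxy-3-{[(1S,2R,4aR,6S)-6-hydroxy-1,2,5,5-tetramethyl-1,2,3,4,4a,5,6,7-octahydronaphthalen-1-yl]methyl}benzaldehyde | C[C@@H]1CC[C@@H]2C(=CC[C@H](O)C2(C)C)[C@@]1(C)Cc1c(O)cc(CO[Si](C)(C)C(C)(C)C)c(C=O)c1O | intermediate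
20 | 2,4-dihydroxy-6-(hydroxymethyl)-3-{[(1S,2R,4aR,6S)-6-hydroxy-1,2,5,5-tetramethyl-1,2,3,4,4a,5,6,7-octahydronaphthalen-1-yl]methyl}benzaldehyde | C[C@@H]1CC[C@@H]2C(=CC[C@H](O)C2(C)C)[C@@]1(C)Cc1c(O)cc(CO)c(C=O)c1O | target

**Step count and risks**

Total step count: 13. Longest linear sequence: 13 steps (steps 1 to 13 from acid 1; enone 7 and bromide 13 are bought).

Steps most likely to fail:

- **Step 6.** Both partners are crowded, so C-alkylation of the tetrasubstituted enolate may be slow, and O-alkylation, proton transfer to the enolate or erosion of the anti selectivity may compete. The fallback sets out from 7 and 6 and comes back at 10. The copper-catalysed AlMe3 addition is run as in step 6, but enolate 8 is silylated with TMSOTf and {[(3R)-2,3-dimethylcyclohex-1-en-1-yl]oxy}trimethylsilane F1 is isolated. F1 and bromide 6 are then combined with ZnBr2 in CH2Cl2. This is a Lewis-acid-promoted SN1-type α-alkylation of a silyl enol ether by a benzylic cation that the two ortho oxygen atoms stabilise; the cation should add anti to the C8 methyl and give 10.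

- **Step 10.** The tertiary C10 radical may be reduced, or may lose hydrogen from C5 instead of C1, and the addition to C5 may occur with poor facial selectivity. The fallback sets out from 16 and comes back at 17. The radical closure is replaced by the cationic epoxy-olefin cyclisation with MeAlCl2 in CH2Cl2 at −78 °C. The epoxide opens at the tertiary C4, the ring B olefin attacks through C5 in the same chair arrangement, and the aluminate takes the proton from C1 in an ene-like manner, since C9 carries no hydrogen. This fallback makes no new compound (none F0).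

- **Step 12.** Formylation next to the silyloxymethyl group may be sluggish, and a second formylation at the other equivalent ring position may follow. The fallback sets out from 18 and comes back at 19. One equivalent of NBS in CH2Cl2 at −78 °C brominates the activated ring once and gives 4-bromo-5-[(tert-butyldimethylsilyloxy)methyl]-2-{[(1S,2R,4aR,6S)-6-hydroxy-1,2,5,5-tetramethyl-1,2,3,4,4a,5,6,7-octahydronaphthalen-1-yl]methyl}benzene-1,3-diol F2. Excess n-BuLi in THF at −78 °C then deprotonates the three OH groups and exchanges bromine for lithium, and DMF delivers the single formyl group of 19.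

Further compounds
F1 | step 6 | {[(3R)-2,3-dimethylcyclohex-1-en-1-yl]oxy}trimethylsilane | C[C@@H]1CCCC(O[Si](C)(C)C)=C1C
F0 | step 10 | none | none
F2 | step 12 | 4-bromo-5-[(tert-butyldimethylsilyloxy)methyl]-2-{[(1S,2R,4aR,6S)-6-hydroxy-1,2,5,5-tetramethyl-1,2,3,4,4a,5,6,7-octahydronaphthalen-1-yl]methyl}benzene-1,3-diol | C[C@@H]1CC[C@@H]2C(=CC[C@H](O)C2(C)C)[C@@]1(C)Cc1c(O)cc(CO[Si](C)(C)C(C)(C)C)c(Br)c1O
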